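**Strategy.** The ten-membered ring is disconnected at C3–C4 (germacrane numbering: ring C1–C10, C14 on C10, C15 on C4, butenolide O–C6–C7=C11(C13)–C12). The C3 carbinol attached to the E-C4(C15)=C5 alkene is read as an aldehyde added across a methyl alkyne. A nickel-catalysed reductive ynal macrocyclization therefore forms the C3–C4 bond, the E-trisubstituted alkene and the C3 stereocentre in one operation, with C6 as the only controlling stereocentre. The precursor is an acyclic (R)-γ-propynyl butenolide whose C7 side chain carries the Z-C1=C10 alkene (from Birch reduction and ozonolysis of 3-methylanisole) and the C3 aldehyde.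

Key step: step 10

Assumption: the route is written for (S,S)-ProPhenol delivering the alkynyl group to the Si face in step 2 and for the 3R alcohol from step 10; both assignments are to be checked (Mosher ester, NOE) before material is carried on, and the last step inverts C3.

**Step 1**
Reactants: 1 but-2-yn-1-ol
Product: 2 but-2-ynal
Conditions: MnO2 (activated, 15 equiv), CH2Cl2, rt; filtered, used as solution
Reagents that add atoms: none
Why: MnO2 oxidation of a propargylic alcohol should stop at the volatile ynal without over-oxidation.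

**Step 2**
Reactants: 2 but-2-ynal; 3 ethyl propiolate (3 equiv)
Product: 4 ethyl (R)-4-hydroxyhepta-2,5-diynoate
Conditions: Me2Zn (3 equiv), (S,S)-ProPhenol (10 mol%), Ph3P=O (20 mol%), toluene, 0 °C
Reagents that add atoms: none
Why: Zinc–ProPhenol asymmetric alkynylation, in which the zinc acetylide of 3 should add to the Si face of the aldehyde inside the chiral dinuclear zinc pocket and so set the carbinol centre (future C6) as R.

**Step 3**
Reactants: 5 3-methylanisole
Product: 6 1-methoxy-5-methylcyclohexa-1,4-diene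
Conditions: Li, NH3 (l), t-BuOH, THF, −78 to −33 °C
Reagents that add atoms: none
Why: Birch reduction leaves the methoxy and methyl groups on sp2 carbons and gives the skipped diene whose ring later fixes the Z alkene.

**Step 4**
Reactants: 6 1-methoxy-5-methylcyclohexa-1,4-diene
Product: 8 methyl (Z)-6,6-dimethoxy-3-methylhex-3-enoate, via aldehyde ester 7 (not isolated)
Conditions: O3 (1.0 equiv), CH2Cl2/MeOH, −78 °C; Me2S; then HC(OMe)3, p-TsOH (cat.), 0 °C
Reagents that add atoms: ozone [O-][O+]=O; trimethyl orthoformate COC(OC)OC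
Why: Chemoselective ozonolysis of the electron-rich enol ether over the trisubstituted alkene should give ester and aldehyde termini with the ring-derived Z-C1=C10 alkene intact, and the labile β,γ-unsaturated aldehyde is masked at once by acetalization.

**Step 5**
Reactants: 8 methyl (Z)-6,6-dimethoxy-3-methylhex-3-enoate
Product: 9 (Z)-6,6-dimethoxy-3-methylhex-3-en-1-ol
Conditions: LiAlH4, Et2O, −20 to 0 °C
Reagents that add atoms: none
Why: Hydride reduction of the ester to the primary alcohol (future C8), to which the acetal and the isolated alkene are inert.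

**Step 6**
Reactants: 9 (Z)-6,6-dimethoxy-3-methylhex-3-en-1-ol
Product: 10 (Z)-6-iodo-1,1-dimethoxy-4-methylhex-3-ene
Conditions: I2, PPh3, imidazole, CH2Cl2, 0 °C
Reagents that add atoms: iodine II
Why: Appel-type iodination of the primary alcohol under imidazole buffering, which should spare the acetal.

**Step 7**
Reactants: 10 (Z)-6-iodo-1,1-dimethoxy-4-methylhex-3-ene (1.3 equiv); 4 ethyl (R)-4-hydroxyhepta-2,5-diynoate
Product: 14 (R)-4-[(Z)-6,6-dimethoxy-3-methylhex-3-en-1-yl]-3-iodo-5-(prop-1-yn-1-yl)furan-2(5H)-one, via Grignard reagent 11 (not isolated), via alkenylcopper adduct 12 (not isolated), via iodo hydroxy ester 13 (not isolated)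
Conditions: 10, Mg, THF, rt; CuBr·SMe2 (1.0 equiv to 11), −78 to −40 °C; 4 (pre-treated with MeMgBr, 1.0 equiv, THF, −78 °C), −78 °C; I2, −78 °C to rt; aq NH4Cl
Reagents that add atoms: iodine II
Why: Syn carbocupration of the ynoate puts the new chain and copper cis, so ester and alkoxide are cis; iodinolysis of the alkenylcopper goes with retention and the cis alkoxide then lactonises, which locks the tetrasubstituted C7=C11 alkene while C6 is untouched.

**Step 8**
Reactants: 14 (R)-4-[(Z)-6,6-dimethoxy-3-methylhex-3-en-1-yl]-3-iodo-5-(prop-1-yn-1-yl)furan-2(5H)-one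
Product: 15 (R)-4-[(Z)-6,6-dimethoxy-3-methylhex-3-en-1-yl]-3-(hydroxymethyl)-5-(prop-1-yn-1-yl)furan-2(5H)-one
Conditions: Bu3SnCH2OH (1.5 equiv), Pd(PPh3)4 (5 mol%), 1,4-dioxane, 80 °C
Reagents that add atoms: (tributylstannyl)methanol OC[Sn](CCCC)(CCCC)CCCC
Why: Stille cross-coupling of the α-iodo butenolide with the hydroxymethylstannane installs C13 under neutral conditions that should not enolise the C6–H bond.

**Step 9**
Reactants: 15 (R)-4-[(Z)-6,6-dimethoxy-3-methylhex-3-en-1-yl]-3-(hydroxymethyl)-5-(prop-1-yn-1-yl)furan-2(5H)-one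
Product: 16 (Z)-6-[(R)-4-(hydroxymethyl)-5-oxo-2-(prop-1-yn-1-yl)-2,5-dihydrofuran-3-yl]-4-methylhex-3-enal
Conditions: 10% aq oxalic acid on SiO2, CH2Cl2, rt; used at once
Reagents that add atoms: water O
Why: Mild heterogeneous acid hydrolysis of the dimethyl acetal frees the β,γ-unsaturated aldehyde without base, so neither migration of the C1=C10 alkene into conjugation nor epimerization at C6 is expected.

**Step 10**
Reactants: 16 (Z)-6-[(R)-4-(hydroxymethyl)-5-oxo-2-(prop-1-yn-1-yl)-2,5-dihydrofuran-3-yl]-4-methylhex-3-enal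
Product: 18 (3R,6R)-3,13-dihydroxygermacra-1(10)Z,4E,7(11)-trien-12,6-olide, via triethylsilyl ether 17 (not isolated)
Conditions: Ni(cod)2 (25 mol%), IMes (1,3-dimesitylimidazol-2-ylidene, 25 mol%), Et3SiH (5 equiv), THF, rt, syringe-pump addition of 16 to 0.005 M; then HF·pyridine, pyridine, THF, 0 °C
Reagents that add atoms: none
Why: Zerovalent nickel bearing the carbene binds alkyne and aldehyde and couples them oxidatively to an oxanickelacyclopentene (C3–C4 bond formed); Et3SiH cleaves the Ni–O bond by σ-bond metathesis and C–H reductive elimination at C5 releases the silyl ether with H and C3 cis, that is the E-C4=C5 alkene, before fluoride frees the diol (any silyl ether formed at C13 is cleaved as well). The closest known reaction type is the nickel-catalysed reductive macrocyclization of ynals with silanes. The ten-membered ring closes in the endo mode with respect to the alkyne, C3 bonding to the distal methyl-bearing carbon C4 so that the alkene is endocyclic. The new C3 stereocentre is controlled by C6: in the product-like nickelacycle the C6–H bond should eclipse the forming alkene to avoid A(1,3) strain with C15, which places the C7 tether on one face, and the aldehyde, whose oxygen is held in the nickelacycle plane, must turn its C2 arm to the same face, which corresponds to the 3R alkoxide. The step needs regioselectivity for C4 over C5, secured by the small carbene ligand (C–C bond at the alkyne carbon with the smaller substituent) and by the disfavoured nine-membered exo ring; it also needs chemoselectivity, secured by the inert tetrasubstituted butenolide alkene, by a free C13 hydroxyl that cannot ionise as an allylic acetate could, and by high dilution against oligomerization.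

**Step 11**
Reactants: 18 (3R,6R)-3,13-dihydroxygermacra-1(10)Z,4E,7(11)-trien-12,6-olide
Product: 19 (3R,6R)-13-acetoxy-3-hydroxygermacra-1(10)Z,4E,7(11)-trien-12,6-olide
Conditions: AcCl (1.05 equiv), 2,4,6-collidine, CH2Cl2, −78 °C
Reagents that add atoms: acetyl chloride CC(Cl)=O
Why: Kinetically selective acylation of the primary C13 hydroxyl over the secondary allylic C3 hydroxyl, which is hindered by the methyl-bearing C4, with a hindered weak base at low temperature.

**Step 12**
Reactants: 19 (3R,6R)-13-acetoxy-3-hydroxygermacra-1(10)Z,4E,7(11)-trien-12,6-olide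
Product: 20 (3S,6R)-13-acetoxy-3-(propanoyloxy)germacra-1(10)Z,4E,7(11)-trien-12,6-olide, the target
Conditions: EtCO2H (3 equiv), PPh3 (3 equiv), DIAD (3 equiv), toluene, 0 °C to rt
Reagents that add atoms: propanoic acid CCC(=O)O
Why: Mitsunobu esterification, in which propanoate displaces the alkoxyphosphonium by SN2 with inversion and so turns the 3R carbinol into the 3S propanoate; the SN2′ path is disfavoured because its terminus C5 sits next to the substituted C6.

**Compound list**

1 | but-2-yn-1-ol | CC#CCO | starting material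
2 | but-2-ynal | CC#CC=O | intermediate
3 | ethyl propiolate | C#CC(=O)OCC | starting material
4 | ethyl (R)-4-hydroxyhepta-2,5-diynoate | CC#C[C@@H](O)C#CC(=O)OCC | intermediate
5 | 3-methylanisole | COc1cccc(C)c1 | starting material
6 | 1-methoxy-5-methylcyclohexa-1,4-diene | COC1=CCC=C(C)C1 | intermediate
7 | methyl (Z)-3-methyl-6-oxohex-3-enoate | COC(=O)C/C(C)=C\CC=O | intermediate (not isolated)
8 | methyl (Z)-6,6-dimethoxy-3-methylhex-3-enoate | COC(=O)C/C(C)=C\CC(OC)OC | intermediate
9 | (Z)-6,6-dimethoxy-3-methylhex-3-en-1-ol | OCC/C(C)=C\CC(OC)OC | intermediate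
10 | (Z)-6-iodo-1,1-dimethoxy-4-methylhex-3-ene | ICC/C(C)=C\CC(OC)OC | intermediate
11 | [(Z)-6,6-dimethoxy-3-methylhex-3-en-1-yl]magnesium iodide | COC(OC)C/C=C(/C)CC[Mg]I | intermediate (not isolated)
12 | alkenylcopper adduct: bromomagnesium alkoxide of ethyl (R)-2-cuprio-3-[(Z)-6,6-dimethoxy-3-methylhex-3-en-1-yl]-4-hydroxyhept-2-en-5-ynoate, ester cis to the carbinol carbon | CCOC(=O)/C([Cu])=C(/CC/C(C)=C\CC(OC)OC)[C@H](O[Mg]Br)C#CC | intermediate (not isolated)
13 | ethyl (R,E)-3-[(Z)-6,6-dimethoxy-3-methylhex-3-en-1-yl]-4-hydroxy-2-iodohept-2-en-5-ynoate | CCOC(=O)/C(I)=C(/CC/C(C)=C\CC(OC)OC)[C@H](O)C#CC | intermediate (not isolated)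
14 | (R)-4-[(Z)-6,6-dimethoxy-3-methylhex-3-en-1-yl]-3-iodo-5-(prop-1-yn-1-yl)furan-2(5H)-one | CC#C[C@H]1OC(=O)C(I)=C1CC/C(C)=C\CC(OC)OC | intermediate
15 | (R)-4-[(Z)-6,6-dimethoxy-3-methylhex-3-en-1-yl]-3-(hydroxymethyl)-5-(prop-1-yn-1-yl)furan-2(5H)-one | CC#C[C@H]1OC(=O)C(CO)=C1CC/C(C)=C\CC(OC)OC | intermediate
16 | (Z)-6-[(R)-4-(hydroxymethyl)-5-oxo-2-(prop-1-yn-1-yl)-2,5-dihydrofuran-3-yl]-4-methylhex-3-enal | CC#C[C@H]1OC(=O)C(CO)=C1CC/C(C)=C\CC=O | intermediate
17 | (3R,6R)-13-hydroxy-3-(triethylsilyloxy)germacra-1(10)Z,4E,7(11)-trien-12,6-olide | CC[Si](CC)(CC)O[C@@H]1C/C=C(/C)CCC2=C(CO)C(=O)O[C@@H]2/C=C/1C | intermediate (not isolated)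
18 | (3R,6R)-3,13-dihydroxygermacra-1(10)Z,4E,7(11)-trien-12,6-olide | O[C@@H]1C/C=C(/C)CCC2=C(CO)C(=O)O[C@@H]2/C=C/1C | intermediate
19 | (3R,6R)-13-acetoxy-3-hydroxygermacra-1(10)Z,4E,7(11)-trien-12,6-olide | O[C@@H]1C/C=C(/C)CCC2=C(COC(C)=O)C(=O)O[C@@H]2/C=C/1C | intermediate
20 | (3S,6R)-13-acetoxy-3-(propanoyloxy)germacra-1(10)Z,4E,7(11)-trien-12,6-olide; [(6Z,9S,10E,11aR)-3-(acetoxymethyl)-6,10-dimethyl-2-oxo-2,4,5,8,9,11a-hexahydrocyclodeca[b]furan-9-yl] propanoate | CCC(=O)O[C@H]1C/C=C(/C)CCC2=C(COC(C)=O)C(=O)O[C@@H]2/C=C/1C | target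

**Step count.** Total: 12 steps. Longest linear sequence: 10 steps (steps 3 to 12, from 3-methylanisole).

**Steps most likely to fail**

1. Step 10. Ring closure may lose to intermolecular coupling or to plain hydrosilylation of the aldehyde; C–C bond formation may occur at the proximal alkyne carbon; zerovalent nickel may ionise the propargylic lactone C–O bond; or the free hydroxyl may slow turnover. The fallback sets out from 15 and replaces the alkyne by a preformed alkenyl iodide. Silylation (TBSCl, imidazole, DMF) should give (R)-3-[(tert-butyldimethylsilyloxy)methyl]-4-[(Z)-6,6-dimethoxy-3-methylhex-3-en-1-yl]-5-(prop-1-yn-1-yl)furan-2(5H)-one F1. Hydrozirconation with Cp2Zr(H)Cl in THF, with zirconium going to the less hindered methyl-bearing carbon, and iodinolysis with I2 should give the (E)-2-iodopropenyl butenolide F2. Acetal hydrolysis as in step 9 should give the iodo aldehyde F3. Nozaki–Hiyama–Kishi macrocyclization (CrCl2, NiCl2 cat., DMSO/THF, high dilution) should close the same C3–C4 bond to (3R,6R)-13-(tert-butyldimethylsilyloxy)-3-hydroxygermacra-1(10)Z,4E,7(11)-trien-12,6-olide F4, drawn as the 3R epimer on the same A(1,3) argument. HF·pyridine then returns the route to 18.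

2. Step 7. The alkenylcopper may equilibrate through its allenoate form before iodination and erode the alkene geometry, or the free alkoxide may lactonise early and the copper–carbon bond may be lost by protonation. The fallback sets out from 4 and separates C–C bond formation from lactonization. TESCl/imidazole should give ethyl (R)-4-(triethylsilyloxy)hepta-2,5-diynoate F5. Addition of the organocopper made from 10 at −78 °C and iodine quench at the same temperature should give ethyl (R,E)-3-[(Z)-6,6-dimethoxy-3-methylhex-3-en-1-yl]-2-iodo-4-(triethylsilyloxy)hept-2-en-5-ynoate F6. TBAF buffered with AcOH removes the silyl group and the freed hydroxy ester should close to 14.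

3. Step 12. In the hindered medium ring the displacement may go with allylic transposition, give elimination to a diene, or invert incompletely; the C3 configuration from step 10 may also be the opposite of the one assumed. The fallback sets out from 19 and sets C3 by reagent control. Dess–Martin oxidation should give (6R)-13-acetoxy-3-oxogermacra-1(10)Z,4E,7(11)-trien-12,6-olide F7. Corey–Bakshi–Shibata reduction with (R)-2-methyl-CBS-oxazaborolidine and catecholborane (toluene, −78 °C), with the α-methyl alkenyl group as the large substituent, should give (3S,6R)-13-acetoxy-3-hydroxygermacra-1(10)Z,4E,7(11)-trien-12,6-olide F8. Propanoic anhydride, DMAP and pyridine then acylate with retention to 20.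

**Further compounds**

F1 | step 10 | (R)-3-[(tert-butyldimethylsilyloxy)methyl]-4-[(Z)-6,6-dimethoxy-3-methylhex-3-en-1-yl]-5-(prop-1-yn-1-yl)furan-2(5H)-one | CC#C[C@H]1OC(=O)C(CO[Si](C)(C)C(C)(C)C)=C1CC/C(C)=C\CC(OC)OC
F2 | step 10 | (R)-3-[(tert-butyldimethylsilyloxy)methyl]-4-[(Z)-6,6-dimethoxy-3-methylhex-3-en-1-yl]-5-[(E)-2-iodoprop-1-en-1-yl]furan-2(5H)-one | C/C(I)=C\[C@H]1OC(=O)C(CO[Si](C)(C)C(C)(C)C)=C1CC/C(C)=C\CC(OC)OC
F3 | step 10 | (Z)-6-{(R)-4-[(tert-butyldimethylsilyloxy)methyl]-2-[(E)-2-iodoprop-1-en-1-yl]-5-oxo-2,5-dihydrofuran-3-yl}-4-methylhex-3-enal | C/C(I)=C\[C@H]1OC(=O)C(CO[Si](C)(C)C(C)(C)C)=C1CC/C(C)=C\CC=O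
F4 | step 10 | (3R,6R)-13-(tert-butyldimethylsilyloxy)-3-hydroxygermacra-1(10)Z,4E,7(11)-trien-12,6-olide | O[C@@H]1C/C=C(/C)CCC2=C(CO[Si](C)(C)C(C)(C)C)C(=O)O[C@@H]2/C=C/1C
F5 | step 7 | ethyl (R)-4-(triethylsilyloxy)hepta-2,5-diynoate | CC#C[C@@H](O[Si](CC)(CC)CC)C#CC(=O)OCC
F6 | step 7 | ethyl (R,E)-3-[(Z)-6,6-dimethoxy-3-methylhex-3-en-1-yl]-2-iodo-4-(triethylsilyloxy)hept-2-en-5-ynoate | CCOC(=O)/C(I)=C(/CC/C(C)=C\CC(OC)OC)[C@H](O[Si](CC)(CC)CC)C#CC
F7 | step 12 | (6R)-13-acetoxy-3-oxogermacra-1(10)Z,4E,7(11)-trien-12,6-olide | O=C1C/C=C(/C)CCC2=C(COC(C)=O)C(=O)O[C@@H]2/C=C/1C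
F8 | step 12 | (3S,6R)-13-acetoxy-3-hydroxygermacra-1(10)Z,4E,7(11)-trien-12,6-olide | O[C@H]1C/C=C(/C)CCC2=C(COC(C)=O)C(=O)O[C@@H]2/C=C/1C
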